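## Analysis of the target

Arteminorin C (22) is a 3,3'-bicoumarin: two 2H-chromen-2-one units joined by a single bond between C3 and C3'. The unprimed half carries oxygen on three neighbouring carbons (6-OMe, 7-OH, 8-OMe), which with O1 on C8a makes four contiguous oxygenated ring carbons. The primed half is a 6',7'-catechol. There is no stereocentre, and the C3–C3' axis is flanked only by C2=O and C4–H on each side, so it rotates freely and nothing stereochemical has to be controlled. The sensitive groups are the free catechol (air oxidation to the ortho-quinone), the phenol wedged between two methoxy groups, and two aryl lactones that open with base or amines. Three hydroxyls must be kept distinct from two methyl ethers throughout. The difficulty is that the two halves differ, so the C3–C3' bond joins two unlike, electron-poor positions, and the O1/C8/C7/C6 oxygen array must be placed without regiochemical ambiguity. The strategy rests on one feature: in each half O1 sits on C8a, and C8a is para to the oxygen on C6 (and, in the unprimed half, ortho to the methoxy on C8). Taking out O1 and O1' therefore leaves 1-indanones whose carbonyl carbon is bonded directly to a donor-activated aryl carbon, and C3–C3' becomes a bond between two ketone alpha-carbons.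

## Retrosynthetic reasoning

22 back to 21. The three O–benzyl bonds are cut. One protecting group serves all three hydroxyls and is orthogonal to the two methyl ethers. It is removed last, by a boron Lewis acid with a cation scavenger, not by hydrogenolysis, which could saturate C3=C4.

21 back to 19. The C3=C4 and C3'=C4' double bonds are returned to single bonds. The forward reaction is a double dehydrogenation. It should be easy because C4 and C4' are benzylic and para to the 7- and 7'-oxygens, and because each event creates an aromatic pyranone. What is gained is sp3 character at C3 and C3', so the bond between the halves becomes an ordinary aliphatic bond. The two stereocentres this introduces are erased again in the forward direction.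

19 back to 16. O1 and O1' are deleted, which reconnects C2 to C8a and C2' to C8a' and contracts both lactones to 1-indanones. Any other way of attaching these oxygens would need an aryl C–H oxidation with a choice of positions, or a free ortho-phenol on an already crowded ring. Here the oxygen enters at exactly the carbon that held the carbonyl, so its position is fixed by the carbon skeleton. The forward reaction is a twofold peracid oxygen insertion with aryl migration, passing through the keto-lactones 17 and 18.

16 back to 9 and 13. The C2–C2' bond of the biindanone is cut. It lies between two ketone alpha-carbons, so one half serves as a stabilised enolate (allyl beta-keto ester 9) and the other as an alpha-bromo ketone (13). Alkylation gives 14, and removal of the allyl ester under neutral conditions gives 16 through acid 15. The allyl ester is chosen so that no strong acid, hot halide salt or hydrogen is needed in the presence of three benzyl ethers and a peri methoxy group. The bromide is placed on the dioxygenated indanone because the trioxygenated ring could brominate at its one free aromatic position.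

9 back to 8 and then 6. The ester carbon is removed (C-acylation of the ketone enolate forward). The benzyl ether, introduced with benzyl bromide 7, is cut back to the phenol 6. Benzylation is placed after ring closure so that no benzyl ether meets strong acid.

6 back to 5. The aryl–acyl bond is cut, which is an intramolecular Friedel-Crafts acylation forward. The aryl ring of 5 is symmetric, so the two ortho positions are identical and only one indanone can form. This delivers the 5,6,7-oxygen pattern with the middle oxygen already distinguished as a phenol.

5 back to 4 and then 1 and 2. The side chain is desaturated to sinapic acid 4, which is cut at the alkene into syringaldehyde 1 and malonic acid 2 (Doebner condensation forward). Hydrogenation is placed before any benzyl group exists.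

13 back to 12, 11 and 10. The C–Br bond is removed, the two benzyl ethers are cut, and the catechol 11 is traced to commercial 5,6-dimethoxy-1-indanone 10. The methyl ethers of this half must be exchanged for benzyl at the very start, because later they could not be told apart from the two that stay.

## Alternatives that were turned down

Alternative 1: The primed pyranone ring is disconnected at C4a'–C4', C8a'–O1', C3'=C4' and O1'–C2'. The benzene ring would come from the symmetric aryne released from silyl triflate A2, C4' from the carbonyl carbon of a formamide, and C2'/C3' from the side chain of coumarin-3-ylacetate A3. In the forward step fluoride unmasks the aryne, which adds across the formamide C=O. The enolate of A3 intercepts the resulting ortho-quinone-methide-type species, amine is lost, and the phenoxide lactonises to A1.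
- For: it is convergent, the primed ring appears directly at the coumarin oxidation level, and the symmetric aryne removes any regiochemical question. On these points it is stronger than the chosen route, which needs a later dehydrogenation.
- Against: A3 is the harder half and is not addressed. It requires a salicylaldehyde with four contiguous oxygens, for which no symmetric, cheap precursor exists, so the difficulty is moved and not solved.
- Against: the methylene of A3 is activated by one ester only and is less acidic than the 1,3-dicarbonyl partners such three-component couplings favour. Direct arylation of the enolate by the aryne is a likely competitor.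
- Against: A1 carries a methylene acetal. Its cleavage needs boron trihalide conditions under which the two aryl methyl ethers compete.
- Comparison: the chosen route obtains both oxygen patterns from 1 and 10, uses one protecting group for all three hydroxyls, and ends with a debenzylation that leaves methyl ethers alone.

Alternative 2: The unprimed benzene ring is built from nothing, cutting C4a–C8a and O1–C2. On heating, cyclobutenone A5 would open to a dienylketene, close in a six-electron electrocyclisation, tautomerise to the phenol and lactonise onto the cis ester to give A4.
- For: every oxygen of the crowded ring is placed by construction, the key step needs no reagent, and the coumarin level is reached directly. In regiocontrol of a ring made de novo it is stronger than a Friedel-Crafts closure would be on an unsymmetrical arene.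
- Against: that advantage is not needed here, since the symmetric ring of 5 closes without a choice.
- Against: A5 requires a dienyl carbanion that already contains a methyl ester and a coumarin lactone to be added to a squaric ester. Such a nucleophile would not survive its own electrophilic groups, so the side chain would have to be assembled afterwards in several steps with control of the Z geometry.
- Against, and decisive: A4 has a methyl ether on O7, whereas 22 needs a free 7-OH. The three oxygens on C6, C7 and C8 all arrive as methyl ethers, and a selective central demethylation next to two benzyl ethers and two lactones would add an uncertain step.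
- Comparison: the chosen route takes the 6,7,8 pattern from 1 with O7 already distinguished as a phenol, and is shorter.

Alternative 3: Both pyranone rings are cut at O1–C8a and O1'–C8a', giving the unsymmetrical dibenzylidenesuccinic acid A7. Under a flavin photocatalyst, visible light and air, both alkenes would isomerise from E to Z and each carboxyl oxygen would attack an ortho carbon of its own aryl ring, giving A6, which is the same structure as 21.
- For: A7 is available in a few steps by two successive Stobbe condensations, and one operation would deliver both rings at the final oxidation level. In step economy this is clearly stronger than the chosen route.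
- Against: the single step must perform four events on a cross-conjugated aryl-diene. This is the parent chromophore of the fulgide family, whose known photochemistry is six-electron closure to dihydronaphthalenes, so an arylnaphthalene path competes directly.
- Against: the dibenzyloxyphenyl ring of A7 has two different ortho positions, so the primed ring could close to the 7',8'-isomer.
- Against: benzylic ether C–H bonds and very electron-rich arenes are themselves substrates for aerobic flavin photooxidation.
- Comparison: the chosen route spreads the risk over ionic steps with predictable outcomes, and the position of each lactone oxygen is fixed by the skeleton of 16, not by a choice between two C–H bonds.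

Key step: step 11

Assumption: compounds 9 and 13 to 20 carry sp3 stereocentres that all become sp2 by step 12, so they are used as racemates or diastereomer mixtures and drawn without descriptors.

## Route

Step 1
Reactants: 1 syringaldehyde; 2 malonic acid
Product: 4 (E)-sinapic acid, via benzylidenemalonic acid 3 (not isolated)
Conditions: pyridine, piperidine (cat.), 80 °C; then aq. HCl
Reagents that add atoms: none
Why: Knoevenagel condensation in the Doebner modification; the arylidene malonic acid 3 loses CO2 in hot pyridine and the E acid results because decarboxylation passes through the less hindered arrangement.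

Step 2
Reactants: 4 (E)-sinapic acid
Product: 5 3-(4-hydroxy-3,5-dimethoxyphenyl)propanoic acid
Conditions: H2 (1 atm), Pd/C, MeOH, rt
Reagents that add atoms: none
Why: Catalytic hydrogenation of a cinnamic acid double bond; no benzyl group is present yet, so nothing else can be reduced.

Step 3
Reactants: 5 3-(4-hydroxy-3,5-dimethoxyphenyl)propanoic acid
Product: 6 6-hydroxy-5,7-dimethoxy-1-indanone
Conditions: P2O5 in MeSO3H (Eaton's reagent), 60 °C; then ice-water
Reagents that add atoms: none
Why: Intramolecular Friedel-Crafts acylation; the attacked carbon is ortho to one methoxy and para to the other, the two ortho positions of the symmetric ring are identical so one indanone forms, and this medium tolerates free phenols.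

Step 4
Reactants: 6 6-hydroxy-5,7-dimethoxy-1-indanone; 7 benzyl bromide
Product: 8 6-benzyloxy-5,7-dimethoxy-1-indanone
Conditions: BnBr, K2CO3, DMF, 60 °C
Reagents that add atoms: benzyl bromide (compound 7, also listed as reactant), BrCc1ccccc1
Why: Williamson etherification of the phenoxide; K2CO3 is too weak to enolise the ketone, so only oxygen is alkylated.

Step 5
Reactants: 8 6-benzyloxy-5,7-dimethoxy-1-indanone
Product: 9 allyl 6-benzyloxy-5,7-dimethoxy-1-oxoindane-2-carboxylate (racemic, keto and enol forms)
Conditions: NaH, (CH2=CHCH2O)2CO, THF, reflux; then AcOH
Reagents that add atoms: diallyl carbonate, C=CCOC(=O)OCC=C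
Why: Claisen-type C-acylation of the ketone enolate by a dialkyl carbonate, driven to completion by deprotonation of the beta-keto ester formed.

Step 6
Reactants: 10 5,6-dimethoxy-1-indanone
Product: 11 5,6-dihydroxy-1-indanone
Conditions: BBr3, CH2Cl2, −78 °C to rt; then H2O
Reagents that add atoms: none
Why: Lewis-acid cleavage of aryl methyl ethers; bromide attacks the methyl group of the boron-complexed ether and the ketone is untouched.

Step 7
Reactants: 11 5,6-dihydroxy-1-indanone; 7 benzyl bromide
Product: 12 5,6-dibenzyloxy-1-indanone
Conditions: BnBr, K2CO3, DMF, 60 °C
Reagents that add atoms: benzyl bromide (compound 7, also listed as reactant), BrCc1ccccc1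
Why: Double Williamson etherification of the catechol under the conditions of step 4.

Step 8
Reactants: 12 5,6-dibenzyloxy-1-indanone
Product: 13 2-bromo-5,6-dibenzyloxy-1-indanone (racemic)
Conditions: CuBr2, EtOAc/CHCl3, reflux
Reagents that add atoms: CuBr2 (copper dibromide), [Cu+2].[Br-].[Br-]
Why: Alpha-bromination of an aryl ketone through its enol with CuBr2, which stops at the monobromide and leaves the aromatic ring and the benzyl ethers alone.

Step 9
Reactants: 9 allyl 6-benzyloxy-5,7-dimethoxy-1-oxoindane-2-carboxylate; 13 2-bromo-5,6-dibenzyloxy-1-indanone
Product: 14 allyl 6-benzyloxy-2-(5,6-dibenzyloxy-1-oxoindan-2-yl)-5,7-dimethoxy-1-oxoindane-2-carboxylate (mixture of diastereomers)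
Conditions: K2CO3, acetone, rt
Reagents that add atoms: none
Why: C-alkylation of a beta-keto ester enolate by an alpha-bromo ketone (SN2, accelerated by the adjacent carbonyl); the two new stereocentres are not controlled because both are removed later.

Step 10
Reactants: 14 allyl 6-benzyloxy-2-(5,6-dibenzyloxy-1-oxoindan-2-yl)-5,7-dimethoxy-1-oxoindane-2-carboxylate
Product: 16 6-benzyloxy-5',6'-dibenzyloxy-5,7-dimethoxy-2,2'-biindan-1,1'-dione (mixture of diastereomers), via beta-keto acid 15 (not isolated)
Conditions: Pd(PPh3)4 (cat.), morpholine, THF, rt to 40 °C
Reagents that add atoms: none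
Why: Tsuji-type deallylation through a pi-allyl palladium complex that morpholine intercepts; the free beta-keto acid 15 loses CO2 under these neutral conditions, so benzyl ethers and the peri methoxy group are not endangered.

Step 11
Reactants: 16 6-benzyloxy-5',6'-dibenzyloxy-5,7-dimethoxy-2,2'-biindan-1,1'-dione
Product: 19 tri-O-benzyl 3,4,3',4'-tetrahydroarteminorin C (7-benzyloxy-6',7'-dibenzyloxy-6,8-dimethoxy-3,3'-bichroman-2,2'-dione; mixture of diastereomers), via primed-ring keto-lactone 17 (not isolated), via unprimed-ring keto-lactone 18 (not isolated)
Conditions: mCPBA, CF3CO2H, CH2Cl2, 0 °C to rt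
Reagents that add atoms: mCPBA (3-chloroperbenzoic acid), OOC(=O)c1cccc(Cl)c1
Why: Baeyer-Villiger oxidation, run twice in one flask. Acid-assisted addition of the peracid to each ketone gives a Criegee adduct, in which the aryl carbon antiperiplanar to the O–O bond shifts from carbon to oxygen as 3-chlorobenzoate leaves. The closest known reaction is the peracid ring expansion of 1-indanones to 3,4-dihydrocoumarins. Each six-membered lactone arises by ring expansion of a five-membered ketone through this 1,2-shift and not by an end-to-end cyclisation, so no closure mode has to be satisfied; the unprimed ring gains O1 between C2 and C8a, the primed ring O1' between C2' and C8a'. No stereocentre is created, and C3 and C3' are untouched and carried as a mixture that step 12 erases. The selectivity needed is migration of aryl in preference to the methine carbon in each adduct; the migrating carbon of the unprimed ring has a para and an ortho methoxy group and that of the primed ring a para benzyloxy group, which stabilise the bridged transition state, while the competing methine is inductively deactivated by the carbonyl-bearing carbon next to it. Either ketone may react first, so both keto-lactones 17 and 18 are expected in passing and both lead to 19. The allyl group was removed in step 10 so no alkene competes for the peracid, and little CF3CO2H and low temperature are used to spare the hindered benzyl ether and to hold back acid-induced furan formation from the 1,4-diketone.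

Step 12
Reactants: 19 tri-O-benzyl 3,4,3',4'-tetrahydroarteminorin C
Product: 21 tri-O-benzyl arteminorin C (7-benzyloxy-6',7'-dibenzyloxy-6,8-dimethoxy-3,3'-bicoumarin), via mono-coumarin 20 (not isolated)
Conditions: DDQ, 1,4-dioxane, reflux
Reagents that add atoms: none
Why: Quinone dehydrogenation of dihydrocoumarins; DDQ abstracts hydride from C4' and C4, which are benzylic and para to the 7'- and 7-benzyloxy donors, and the acidic proton at C3' or C3 is then lost to give an aromatic pyranone. The primed ring, whose para donor is unhindered, should react first (20), and phenyl-type benzyl ethers of phenols are not attacked by DDQ.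

Step 13
Reactants: 21 tri-O-benzyl arteminorin C
Product: 22 arteminorin C (6',7,7'-trihydroxy-6,8-dimethoxy-3,3'-bicoumarin)
Conditions: BCl3, C6HMe5, CH2Cl2, −78 °C; then H2O
Reagents that add atoms: none
Why: Lewis-acid debenzylation with pentamethylbenzene as benzyl-cation scavenger; at −78 °C BCl3 ionises benzyl aryl ethers but not methyl ethers that lack an ortho carbonyl, and the coumarin double bonds, which hydrogenolysis could reduce, are not touched.

## Compound list

1 | syringaldehyde (4-hydroxy-3,5-dimethoxybenzaldehyde) | COc1cc(C=O)cc(OC)c1O | starting material
2 | malonic acid | OC(=O)CC(=O)O | starting material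
3 | (4-hydroxy-3,5-dimethoxybenzylidene)malonic acid | COc1cc(C=C(C(=O)O)C(=O)O)cc(OC)c1O | intermediate
4 | (E)-sinapic acid | COc1cc(/C=C/C(=O)O)cc(OC)c1O | intermediate
5 | 3-(4-hydroxy-3,5-dimethoxyphenyl)propanoic acid | COc1cc(CCC(=O)O)cc(OC)c1O | intermediate
6 | 6-hydroxy-5,7-dimethoxy-1-indanone | COc1cc2CCC(=O)c2c(OC)c1O | intermediate
7 | benzyl bromide | BrCc1ccccc1 | starting material
8 | 6-benzyloxy-5,7-dimethoxy-1-indanone | COc1cc2CCC(=O)c2c(OC)c1OCc1ccccc1 | intermediate
9 | allyl 6-benzyloxy-5,7-dimethoxy-1-oxoindane-2-carboxylate (racemic) | COc1cc2CC(C(=O)OCC=C)C(=O)c2c(OC)c1OCc1ccccc1 | intermediate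
10 | 5,6-dimethoxy-1-indanone | COc1cc2CCC(=O)c2cc1OC | starting material
11 | 5,6-dihydroxy-1-indanone | Oc1cc2CCC(=O)c2cc1O | intermediate
12 | 5,6-dibenzyloxy-1-indanone | O=C1CCc2cc(OCc3ccccc3)c(OCc3ccccc3)cc12 | intermediate
13 | 2-bromo-5,6-dibenzyloxy-1-indanone (racemic) | O=C1C(Br)Cc2cc(OCc3ccccc3)c(OCc3ccccc3)cc12 | intermediate
14 | allyl 6-benzyloxy-2-(5,6-dibenzyloxy-1-oxoindan-2-yl)-5,7-dimethoxy-1-oxoindane-2-carboxylate (mixture of diastereomers) | COc1cc2CC(C(=O)OCC=C)(C3Cc4cc(OCc5ccccc5)c(OCc5ccccc5)cc4C3=O)C(=O)c2c(OC)c1OCc1ccccc1 | intermediate
15 | 6-benzyloxy-2-(5,6-dibenzyloxy-1-oxoindan-2-yl)-5,7-dimethoxy-1-oxoindane-2-carboxylic acid (mixture of diastereomers) | COc1cc2CC(C(=O)O)(C3Cc4cc(OCc5ccccc5)c(OCc5ccccc5)cc4C3=O)C(=O)c2c(OC)c1OCc1ccccc1 | intermediate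
16 | 6-benzyloxy-5',6'-dibenzyloxy-5,7-dimethoxy-2,2'-biindan-1,1'-dione (mixture of diastereomers) | COc1cc2CC(C3Cc4cc(OCc5ccccc5)c(OCc5ccccc5)cc4C3=O)C(=O)c2c(OC)c1OCc1ccccc1 | intermediate
17 | 6,7-dibenzyloxy-3-(6-benzyloxy-5,7-dimethoxy-1-oxoindan-2-yl)chroman-2-one (mixture of diastereomers) | COc1cc2CC(C3Cc4cc(OCc5ccccc5)c(OCc5ccccc5)cc4OC3=O)C(=O)c2c(OC)c1OCc1ccccc1 | intermediate
18 | 7-benzyloxy-3-(5,6-dibenzyloxy-1-oxoindan-2-yl)-6,8-dimethoxychroman-2-one (mixture of diastereomers) | COc1cc2CC(C3Cc4cc(OCc5ccccc5)c(OCc5ccccc5)cc4C3=O)C(=O)Oc2c(OC)c1OCc1ccccc1 | intermediate
19 | tri-O-benzyl 3,4,3',4'-tetrahydroarteminorin C (mixture of diastereomers) | COc1cc2CC(C3Cc4cc(OCc5ccccc5)c(OCc5ccccc5)cc4OC3=O)C(=O)Oc2c(OC)c1OCc1ccccc1 | intermediate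
20 | 6,7-dibenzyloxy-3-(7-benzyloxy-6,8-dimethoxy-2-oxochroman-3-yl)-2H-chromen-2-one (racemic) | COc1cc2CC(c3cc4cc(OCc5ccccc5)c(OCc5ccccc5)cc4oc3=O)C(=O)Oc2c(OC)c1OCc1ccccc1 | intermediate
21 | tri-O-benzyl arteminorin C | COc1cc2cc(-c3cc4cc(OCc5ccccc5)c(OCc5ccccc5)cc4oc3=O)c(=O)oc2c(OC)c1OCc1ccccc1 | intermediate
22 | arteminorin C | COc1cc2cc(-c3cc4cc(O)c(O)cc4oc3=O)c(=O)oc2c(OC)c1O | target

## Step count and risks

Total step count: 13. Longest linear sequence: 10 steps (steps 1, 2, 3, 4, 5, 9, 10, 11, 12 and 13, from 1); the branch from 10 adds steps 6, 7 and 8.

Least certain steps: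

Step 11 (key step). The most likely failure is acid-promoted cyclodehydration of the 1,4-diketone to a fused furan before oxygen insertion, since the substrate is a Paal-Knorr precursor. The oxidation may also stall after the first insertion, the methine may migrate in place of aryl in one half, or the hindered benzyl ether may be lost to acid. The fallback moves the first oxygen insertion ahead of the C–C bond formation, so that peracid and acid never meet a 1,4-diketone. It sets out from 12 and 9 and returns at 17.
- 12 is ring-expanded alone with mCPBA and CF3CO2H to 6,7-dibenzyloxychroman-2-one F1, the plain indanone case.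
- The lithium enolate of F1 (LiN(SiMe3)2, THF, −78 °C) is brominated with N-bromosuccinimide to 3-bromo-6,7-dibenzyloxychroman-2-one F2.
- F2 alkylates the enolate of 9 (K2CO3, acetone) to allyl 6-benzyloxy-2-(6,7-dibenzyloxy-2-oxochroman-3-yl)-5,7-dimethoxy-1-oxoindane-2-carboxylate F3.
- Pd(OAc)2 and PPh3 with HCO2H and Et3N, a scavenger that cannot aminolyse the aryl lactone, remove the allyl group. The acid F4 (6-benzyloxy-2-(6,7-dibenzyloxy-2-oxochroman-3-yl)-5,7-dimethoxy-1-oxoindane-2-carboxylic acid) loses CO2 to give 17.
- 17 is isolated and taken to 19 by a single oxygen insertion.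

Step 9. The alkylation creates a quaternary carbon next to a tertiary one, so the displacement may be slow. Two side paths are plausible: halogen transfer from 13 to the enolate of 9, or loss of HBr from 13 followed by conjugate addition, which would join the halves through the wrong carbon. The fallback is a silicon-tethered oxidative enolate coupling, setting out from 8 and 12 and returning at 16.
- The lithium enolate of 8 (LiN(i-Pr)2, THF, −78 °C) is silylated with i-Pr2SiCl2 to the chlorodiisopropylsilyl enol ether F5.
- The lithium enolate of 12 is added to give the unsymmetrical diisopropylsilyl bis-enol ether F6.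
- Oxidation with (NH4)2Ce(NO3)6 and NaHCO3 in MeCN at −10 °C couples the two enol carbons within the tether and gives 16 directly.

Step 12. The second dehydrogenation may be incomplete, because the benzyloxy group on C7 is twisted between two methoxy groups and donates poorly to C4. Prolonged heating with DDQ may then lead to oxidation at other benzylic sites. The fallback replaces hydride abstraction by enolate chemistry, setting out from 19 and returning at 21.
- 19 is converted with LiN(SiMe3)2 and Me3SiCl (internal quench, THF, −78 °C) into the bis(trimethylsilyl ketene acetal) F7.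
- F7 is treated with Pd(OAc)2 in MeCN (Saegusa-Ito dehydrosilylation with stoichiometric divalent palladium), giving 21 after beta-hydride elimination towards C4 and C4'.

Step 3. The free phenol may be acylated intermolecularly to oligomeric aryl esters, or the electron-rich phenol may be sulfonated or degraded in the hot acid medium. The fallback closes the ring on a protected phenol by an acid chloride Friedel-Crafts reaction, setting out from 5 and returning at 6.
- 5 is acetylated (Ac2O, pyridine; aqueous work-up) to 3-(4-acetoxy-3,5-dimethoxyphenyl)propanoic acid F8.
- (COCl)2 with catalytic DMF gives the acid chloride F9 (3-(4-acetoxy-3,5-dimethoxyphenyl)propanoyl chloride).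
- SnCl4 in CH2Cl2 at −20 °C closes F9 to 6-acetoxy-5,7-dimethoxy-1-indanone F10.
- K2CO3 in MeOH removes the acetate and gives 6.

## Further compounds

F1 | step 11 | 6,7-dibenzyloxychroman-2-one | O=C1CCc2cc(OCc3ccccc3)c(OCc3ccccc3)cc2O1
F2 | step 11 | 3-bromo-6,7-dibenzyloxychroman-2-one (racemic) | O=C1Oc2cc(OCc3ccccc3)c(OCc3ccccc3)cc2CC1Br
F3 | step 11 | allyl 6-benzyloxy-2-(6,7-dibenzyloxy-2-oxochroman-3-yl)-5,7-dimethoxy-1-oxoindane-2-carboxylate (mixture of diastereomers) | COc1cc2CC(C(=O)OCC=C)(C3Cc4cc(OCc5ccccc5)c(OCc5ccccc5)cc4OC3=O)C(=O)c2c(OC)c1OCc1ccccc1
F4 | step 11 | 6-benzyloxy-2-(6,7-dibenzyloxy-2-oxochroman-3-yl)-5,7-dimethoxy-1-oxoindane-2-carboxylic acid (mixture of diastereomers) | COc1cc2CC(C(=O)O)(C3Cc4cc(OCc5ccccc5)c(OCc5ccccc5)cc4OC3=O)C(=O)c2c(OC)c1OCc1ccccc1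
F5 | step 9 | (6-benzyloxy-5,7-dimethoxy-1H-inden-3-yl)oxy(chloro)diisopropylsilane | COc1cc2CC=C(O[Si](Cl)(C(C)C)C(C)C)c2c(OC)c1OCc1ccccc1
F6 | step 9 | (6-benzyloxy-5,7-dimethoxy-1H-inden-3-yl)oxy(5,6-dibenzyloxy-1H-inden-3-yl)oxydiisopropylsilane | COc1cc2CC=C(O[Si](C(C)C)(C(C)C)OC3=CCc4cc(OCc5ccccc5)c(OCc5ccccc5)cc34)c2c(OC)c1OCc1ccccc1
F7 | step 12 | 7-benzyloxy-6',7'-dibenzyloxy-6,8-dimethoxy-2,2'-bis(trimethylsilyloxy)-4H,4'H-3,3'-bichromene | COc1cc2CC(C3=C(O[Si](C)(C)C)Oc4cc(OCc5ccccc5)c(OCc5ccccc5)cc4C3)=C(O[Si](C)(C)C)Oc2c(OC)c1OCc1ccccc1
F8 | step 3 | 3-(4-acetoxy-3,5-dimethoxyphenyl)propanoic acid | COc1cc(CCC(=O)O)cc(OC)c1OC(C)=O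
F9 | step 3 | 3-(4-acetoxy-3,5-dimethoxyphenyl)propanoyl chloride | COc1cc(CCC(=O)Cl)cc(OC)c1OC(C)=O
F10 | step 3 | 6-acetoxy-5,7-dimethoxy-1-indanone | COc1cc2CCC(=O)c2c(OC)c1OC(C)=O
A1 | alternative 1 | 7-O-benzyl-6',7'-O-methylene arteminorin C | COc1cc2cc(-c3cc4cc5OCOc5cc4oc3=O)c(=O)oc2c(OC)c1OCc1ccccc1
A2 | alternative 1 | 6-(trimethylsilyl)-1,3-benzodioxol-5-yl trifluoromethanesulfonate | C[Si](C)(C)c1cc2OCOc2cc1OS(=O)(=O)C(F)(F)F
A3 | alternative 1 | methyl (7-benzyloxy-6,8-dimethoxy-2-oxo-2H-chromen-3-yl)acetate | COC(=O)Cc1cc2cc(OC)c(OCc3ccccc3)c(OC)c2oc1=O
A4 | alternative 2 | 7-O-methyl-6',7'-di-O-benzyl arteminorin C | COc1cc2cc(-c3cc4cc(OCc5ccccc5)c(OCc5ccccc5)cc4oc3=O)c(=O)oc2c(OC)c1OC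
A5 | alternative 2 | methyl (2Z,4E)-2-(6,7-dibenzyloxy-2-oxo-2H-chromen-3-yl)-5-(1,2,3-trimethoxy-4-oxocyclobut-2-en-1-yl)penta-2,4-dienoate (racemic) | COC1=C(OC)C(OC)(/C=C/C=C(\C(=O)OC)c2cc3cc(OCc4ccccc4)c(OCc4ccccc4)cc3oc2=O)C1=O
A6 | alternative 3 | tri-O-benzyl arteminorin C | COc1cc2cc(-c3cc4cc(OCc5ccccc5)c(OCc5ccccc5)cc4oc3=O)c(=O)oc2c(OC)c1OCc1ccccc1
A7 | alternative 3 | (2E,3E)-2-(4-benzyloxy-3,5-dimethoxybenzylidene)-3-(3,4-dibenzyloxybenzylidene)succinic acid | COc1cc(/C=C(/C(=O)O)\C(=C/c2ccc(OCc3ccccc3)c(OCc3ccccc3)c2)C(=O)O)cc(OC)c1OCc1ccccc1
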